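Minutes on the flask. Minuted first: [substrate], [target] and [over-reacted product] add up to the substrate charged, so what the substrate readings and target readings do not cover is over-reacted product.

| flask | substrate | reagent in the second phase | remark | time | volume of the second phase over the first |
|---|---|---|---|---|---|
| Tuesday's | 11 mM | 0.45 equiv | run made earlier |  |  |
| Wednesday's | 11 mM | 0.68 equiv | run made earlier |  |  |
| flask | 11 mM | 0.900 equiv |  | 6.0 h | 1.0 |

| run | time / h | target / % | substrate / % |
|---|---|---|---|
| Tuesday's | 0.417 | 1.1 | 99.3 |
| Tuesday's | 1.33 | 6.4 | 92.4 |
| Tuesday's | 2.50 | 9.5 | 89.5 |
| Tuesday's | 4.00 | 13.8 | 83.7 |
| Wednesday's | 0.417 | 3.2 | 96.7 |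
| Wednesday's | 1.33 | 9.1 | 91.5 |
| Wednesday's | 2.50 | 14.7 | 85.5 |
| Wednesday's | 4.00 | 19.0 | 79.9 |

(each reading ± 1 percentage point)

- in the second phase: reagent in the second phase; everything else is in the first
- charges count per volume of the first phase; a concentration in a rate is the amount of a species over the volume of its own phase; every rate counts per litre of the first phase
- reactions considered so far: substrate + reagent in the reaction phase -> target; reagent in the reaction phase + target -> over-reacted product; reagent in the reaction phase <-> reagent in the second phase; reagent in the reaction phase -> decomposed reagent
- the earlier runs hold the two phases in the same ratio of volumes as the flask asked about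

- amount of target at 6.0 h, in percent of the substrate charged
- the change that raises the amount of target at 6.0 h, in percent of the substrate charged most ("none" if none brings more than 2 percentage points) (theta / beta / none)
- amount of target at 6.0 h, in percent of the substrate charged, after beta

I argued for counting lifetimes. The logarithm of the substrate fraction left measures the exposure, the time integral of [reagent in the reaction phase]. If that reagent is lost pseudo-first-order, exposure grows as 1 − exp(−t/τ) and in proportion to the charge. Pooled over both runs, exposure at 4.00 h stands to that at 1.33 h as 2.40. The first time is 3 times the second, so this reads τ = 5.44 h, the exposure lifetime, a loose reading given the scatter. The runs give 0.356 of exposure per equivalent by 4.00 h.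

For this flask I reckoned 66.3% substrate left. The balance gap at 4.00 h, taken as 0.543 times conversion squared, then leaves 27.5% target. On this reckoning, with the time and the substrate held, doubling the charge squares the fraction left, giving 39.0% target. The first readings show a summed exposure 1.6 percentage points short of a start without lag, over two readings each good to 1 point. I read no lag and put theta below 2 points.

The forecaster tabled 27.5%, beta and 44%, holding that “Reagent must therefore be feeding in slowly from the second phase, with a large share wasted”, and put theta at about 4 points. The forecast's figure after beta stands higher than my 39.0%.

The flask gives 28.8% target, beta as the best change and 41.8% after it. Beta brings 13 points, theta 0.11 points.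

    substrate + reagent in the reaction phase → target (k = 0.400 M⁻¹ min⁻¹)
    reagent in the reaction phase + target → over-reacted product (k = 0.260 M⁻¹ min⁻¹)
    reagent in the reaction phase ⇌ reagent in the second phase, rate k3*([reagent in the reaction phase] - [reagent in the second phase]/K3) per volume of the first phase (partition coefficient = 1.20, kL = 0.170 min⁻¹)
    reagent in the reaction phase → decomposed reagent (k = 0.00210 min⁻¹)

This flask keeps 67% substrate at 6.00 h, against the 66.3% reckoned, and the pace of crossing hardly moves its target. The neighbouring flask is the same flask read at 2.5 h. With the same τ of 5.44 h, the exposure there leaves 79.7% substrate, and the balance gap then gives 18.1% target. That neighbouring flask holds 80.8% substrate and 17.9% target.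

The earlier runs and the new flask are simulated on assumed constants, and the scatter is random.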